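## The problem

Gancaonin G (14) is an isoflavone: a 4H-chromen-4-one, with ring A fused to the pyranone ring C through C4a–C8a, carrying a 4-hydroxyphenyl group (ring B) on C3. It has no stereocentre, and the prenyl double bond ends in two methyl groups, so there is no stereochemistry to control and none that could help. The difficulty is ring A, where four neighbouring positions all differ: a hydroxyl at C5 hydrogen-bonded to the C4 carbonyl, a 3-methylbut-2-enyl group at C6, a methoxyl at C7 and hydrogen at C8. The carbon substituent must go to C6 and not to the electronically similar C8, and the oxygens at C5, C7 and O1 must be told apart. The prenyl group is the fragile part: beside the C5 hydroxyl it closes to a 2,2-dimethylchroman under protic or Lewis acid, it is reduced under the hydrogenolysis used for benzyl ethers, and a metathesis catalyst would engage it. The pyranone is opened at C2 by hard nucleophiles and hot base, and the two phenols differ sharply, the C5 hydroxyl being chelated and the 4'-hydroxyl ordinary. The handle for the key step is the C2=C3 double bond: C2 carries only hydrogen and is bound to the aryl ether oxygen O1, while C3 carries ring B and is bound to the C4 ketone. This alkene can therefore be read as the metathesis product of an aryl vinyl ether (O1–CH=CH2) and the methylene of an alpha-aryl enone (CH2=C3(Ar)–C4=O), which closes ring C at carbon with O1 and C4 already fixed on ring A.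

## Retrosynthesis

**C6–prenyl bond.** The first cut is the bond from C6 to the prenyl CH2, taking 14 back to aryl iodide 12 and tributyl(3-methylbut-2-enyl)stannane 13. Direct C-prenylation of a phloroglucinol-type ring gives C6, C8 and O-alkylated products, and Claisen routes deliver the 1,1-dimethylallyl group or send the chain to C8. A cross-coupling puts the chain exactly where the halogen sits, and doing it last means the prenyl group never meets acid, oxidant or a metathesis catalyst. Compound 12 has no sensitive alkene. The forward Stille coupling must transfer the allyl group through its primary carbon and tolerate two free phenols.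

**Benzyl ether, C6–I bond and C5 methyl ether.** Iodide 12 is traced to its 4'-benzyl ether 11, 11 to the iodine-free phenol 10, and 10 to the 5,7-dimethyl ether 9. The order follows from what each forward step needs. Iodination is directed to C6 by the free, chelated C5 hydroxyl, and it needs ring B masked so that the 4'-phenol is not iodinated. The benzyl group comes off with BCl3 before the prenyl group exists, and cannot be removed by hydrogenolysis once iodine or the prenyl group is present. The chelation-controlled demethylation distinguishes the C5 from the C7 methoxyl without any extra protecting group. Compound 9 is a plain, robust isoflavone.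

**C2=C3 bond (key cut).** Isoflavone 9 is opened across C2=C3 to the vinyl ether–enone 8; in the forward reaction the two terminal CH2 groups are lost as gas. The classical neighbours close ring C at O1–C2 from a deoxybenzoin and a one-carbon electrophile, or attach ring B to a 3-halochromone. The metathesis cut instead brings C2 in as a vinyl group on O1 and C3 together with ring B as a 1-arylvinyl unit, and both arrive on simple precursors. The forward step asks a catalyst to turn over an oxygen-substituted alkylidene and to accept a hindered, electron-poor 1,1-disubstituted alkene, which points to the molybdenum imido alkylidene Mo(N-2,6-iPr2C6H3)(CHCMe2Ph)[OCMe(CF3)2]2 and away from ruthenium carbenes. Benzyl is chosen for O4' because it is inert to this catalyst and to everything before it.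

**C4 oxidation level and C3–C4 bond.** Enone 8 is taken back to the racemic allylic alcohol 7, and 7 is cut between the carbinol carbon (C4) and the vinyl carbon (C3) into aldehyde 3 and the 1-arylvinyl Grignard reagent 6. Reagent 6 comes from bromoalkene 5, which is made from 4'-(benzyloxy)acetophenone 4. The alternative cut at C4–C4a would need acylation of an electron-rich arene with a labile alpha-arylacrylic acid derivative under Lewis acid, which the vinyl ether would not survive. Adding a vinyl metal to an aldehyde and oxidising with MnO2 is neutral throughout. The forward steps must be worked up without acid, because 7 is a doubly activated carbinol on a trioxygenated ring and 8 is a reactive enone.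

**O1–vinyl bond.** Aldehyde 3 is cut at the O–CH=CH2 bond to 2-hydroxy-4,6-dimethoxybenzaldehyde 1 and vinyl acetate 2. Compound 1 already holds all three ring A oxygens in the right pattern, with the one free hydroxyl destined to become O1. A vinyl transfer catalysed by [Ir(cod)Cl]2 does the job in one step, against two steps for alkylation and elimination. The forward reaction must vinylate a hindered, hydrogen-bonded phenol without touching the aldehyde.

## Roads not taken

Alternative 1: The cut is made through O1–C8a and C4–C4a at once. It leads to the aryne precursor 3,5-dimethoxy-4-(3-methylbut-2-enyl)-2-(trimethylsilyl)phenyl trifluoromethanesulfonate A2 and to [4-(methoxymethoxy)phenyl]acetic acid A3. In the forward step CsF releases the aryne from A2, the carboxylate oxygen of A3 adds to the aryne carbon remote from the flanking methoxyl, the aryl anion formed beside that methoxyl attacks the acyl carbon, and collapse gives the ortho-hydroxy deoxybenzoin 1-[2-hydroxy-4,6-dimethoxy-5-(3-methylbut-2-enyl)phenyl]-2-[4-(methoxymethoxy)phenyl]ethanone A1.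
- Merits: the route is convergent, the whole ring A pattern of A1 including the prenyl group at C6 is already fixed in A2, and the methoxyl on the aryne steers the insertion the right way. In convergence and in the security of the C6 regiochemistry it is better than the chosen plan, which settles that question only at a late iodination.
- Weak points: A2 is a pentasubstituted arene with adjacent silyl and triflate groups and a prenyl group between two methoxyls, and making it would take more steps than the whole chosen route up to its key step. Simple O-arylation of A3 competes with insertion, and an aryne can react with the prenyl alkene in an ene reaction. The key step closes no ring, so A1 still needs a one-carbon insertion at C2 to build ring C. After that the C5 methoxyl must be cleaved by a Lewis acid beside the prenyl group and the methoxymethyl ether removed by acid, which are the conditions that close the chroman.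
- Comparison: the chosen plan sets against this its catalogue building blocks, four steps to the key substrate, a key step that closes ring C itself, and a prenyl group that arrives last.

Alternative 2: All of ring A is disconnected (C8–C8a, C7–C8, C5–C6 and C4a–C5) into the diazoketone 2-diazo-1-{5-[4-(tert-butyldimethylsilyloxy)phenyl]-4-oxo-4H-pyran-2-yl}ethanone A5 and the alkoxyalkyne 1-methoxy-5-methylhex-4-en-1-yne A6. On irradiation a Wolff rearrangement of A5 gives a pyranonyl ketene, which adds to the electron-rich alkyne A6 in a [2+2] sense. The four-membered ring opens in a four-electron process to a dienylketene, and this closes in a six-electron electrocyclisation onto the pyranone carbon that becomes C4a. Tautomerisation gives 4'-O-tert-butyldimethylsilyl gancaonin G A4, with the C5 hydroxyl, the C6 prenyl group and the C7 methoxyl placed by the mechanism.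
- Merits: this is the most economical answer to ring A. It needs no protecting group on O5, no selective demethylation and no halogenation, and the endgame from A4 is a single fluoride desilylation that the prenyl group tolerates. After the key step it is shorter and more secure in regiochemistry than the chosen plan.
- Weak points: A5 has to be built from a pyranone acid that is not a catalogue compound, and A6 is a hydrolytically fragile ynol ether that also needs several steps. The 4-pyranone is itself a photoactive chromophore prone to rearrangement under the light needed for the Wolff step. The pyranone double bond must act as the vinyl part of the ketene and then take part in the electrocyclisation, which interrupts its vinylogous ester conjugation and has no close model. The prenyl alkene is also a possible partner for the ketene intermediates.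
- Comparison: the chosen plan offers a thermal, catalyst-controlled key step on a substrate four steps from commercial materials, later steps that each have direct counterparts in flavonoid chemistry, and a classical rescue from the same intermediate.

Alternative 3: Ring C is cut at C4a–C4 and C3–C4, with carbon monoxide as C4, leaving the aryl iodide enol ether 1-iodo-2,4-dimethoxy-6-{(E)-2-[4-(methoxymethoxy)phenyl]ethenyloxy}-3-(3-methylbut-2-enyl)benzene A8. Under CO with Pd(OAc)2, PCy3 and CsOPiv, zerovalent palladium inserts into the C4a–I bond of A8, CO inserts, and the nucleophilic enol ether carbon C3 attacks the acylpalladium. Loss of a proton gives 5,7-dimethoxy-4'-(methoxymethoxy)-6-(3-methylbut-2-enyl)isoflavone A7.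
- Merits: the ketone and ring C are made together from a cheap C1 source, the prenyl position is fixed in the arene, and the catalyst is robust and tin-free. In these respects it is better than the chosen plan.
- Weak points: the arylpalladium is flanked by two ortho oxygens, so CO uptake must outrun direct closure onto the enol ether, which would give a five-membered ring. The six-membered closure of an acylpalladium onto an enol ether carbon is itself without close precedent. Making A8 needs a regiodefined iodination between two oxygens of a prenylated phloroglucinol ether, so the regiochemical question is moved, not removed. A7 must still lose its C5 methyl and its methoxymethyl group under Lewis and protic acid beside the prenyl group, and palladium hydrides can shift the prenyl double bond.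
- Comparison: the chosen plan has simpler access to its substrate, a ring closure that can only give the six-membered ring, and no exposure of the prenyl group to acid.

Key step: step 5

## Route

Assumption: bromoalkene 5 and enone 8 are used within hours of preparation, and Mo(N-2,6-iPr2C6H3)(CHCMe2Ph)[OCMe(CF3)2]2 and stannane 13 are taken as catalogue reagents handled under argon.

Step 1
Reactants: 1 2-hydroxy-4,6-dimethoxybenzaldehyde; 2 vinyl acetate
Product: 3 2,4-dimethoxy-6-(vinyloxy)benzaldehyde
Conditions: [Ir(cod)Cl]2 (2 mol%), Na2CO3 (0.6 equiv), vinyl acetate (3 equiv), toluene, 100 °C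
Reagents that add atoms: none
Why: Transfer vinylation of a phenol with vinyl acetate catalysed by [Ir(cod)Cl]2 (addition of the phenoxide to the coordinated vinyl ester, then loss of acetate); the carbonate base does not harm the non-enolisable aldehyde, and the aryl vinyl ether is stable in the basic medium.

Step 2
Reactants: 4 4'-(benzyloxy)acetophenone
Product: 5 1-(benzyloxy)-4-(1-bromovinyl)benzene
Conditions: P(OPh)3, Br2, CH2Cl2, −60 °C; then 4, Et3N, −60 °C to reflux
Reagents that add atoms: bromine, BrBr
Why: Conversion of an aryl methyl ketone into the 1-bromoalkene with preformed triphenyl phosphite dibromide and triethylamine (activation of the carbonyl oxygen on phosphorus, bromide attack, elimination); bromine is bound to phosphorus before the ketone is added, so the electron-rich ring should not be brominated, and the labile bromide is filtered through basic alumina and used at once.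

Step 3
Reactants: 5 1-(benzyloxy)-4-(1-bromovinyl)benzene; 3 2,4-dimethoxy-6-(vinyloxy)benzaldehyde
Product: 7 rac-2-[4-(benzyloxy)phenyl]-1-[2,4-dimethoxy-6-(vinyloxy)phenyl]prop-2-en-1-ol, via 1-[4-(benzyloxy)phenyl]vinylmagnesium bromide 6 (not isolated)
Conditions: Mg turnings, I2 (cat.), THF, 25–40 °C; then 3, THF, −40 to 0 °C; pH 7 phosphate buffer
Reagents that add atoms: none
Why: Magnesium insertion into the vinylic C–Br bond and 1,2-addition of the 1-arylvinyl Grignard reagent to an aldehyde that has no enolisable position; the carbinol centre forms as the racemate and is erased in the next step, and the neutral work-up spares the acid-labile, doubly activated alcohol and the vinyl ether.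

Step 4
Reactants: 7 rac-2-[4-(benzyloxy)phenyl]-1-[2,4-dimethoxy-6-(vinyloxy)phenyl]prop-2-en-1-ol
Product: 8 2-[4-(benzyloxy)phenyl]-1-[2,4-dimethoxy-6-(vinyloxy)phenyl]prop-2-en-1-one
Conditions: activated MnO2 (15 equiv), CH2Cl2, 20 °C; filter through Celite, concentrate cold, dry by benzene azeotrope
Reagents that add atoms: none
Why: Heterogeneous MnO2 oxidation of an alcohol that is both allylic and benzylic; the medium is neutral and non-aqueous, so the vinyl ether is not hydrolysed, and the enone is kept cold and dilute and carried straight into the metathesis to forestall dimerisation or polymerisation.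

Step 5
Reactants: 8 2-[4-(benzyloxy)phenyl]-1-[2,4-dimethoxy-6-(vinyloxy)phenyl]prop-2-en-1-one
Product: 9 4'-benzyloxy-5,7-dimethoxyisoflavone
Conditions: Mo(N-2,6-iPr2C6H3)(CHCMe2Ph)[OCMe(CF3)2]2 (15 mol%), benzene (0.01 M), 60 °C, slow argon sweep
Reagents that add atoms: none
Why: Proposed new method: the alkylidene of Mo(N-2,6-iPr2C6H3)(CHCMe2Ph)[OCMe(CF3)2]2 is expected to exchange first with the unhindered monosubstituted vinyl ether of 8 to give an aryloxymethylidene, which adds across the tethered 1,1-disubstituted enone alkene to a molybdacyclobutane; cycloreversion leaves the C2=C3 double bond in the ring and a methylidene that carries the chain, while ethylene is swept out with the argon. The closest known reaction type is the ring-closing metathesis of enol ethers bearing a second alkene to benzofurans, chromenes and dihydropyrans with this class of molybdenum imido alkylidene, together with ring-closing metathesis of acrylates and enones to unsaturated lactones and cyclic enones; a vinyl ether paired with an alpha-aryl enone to give a 4-pyranone has not been shown. Ring C closes as a six-membered ring by formation of the endocyclic C2=C3 alkene from the two terminal alkenes, both methylene carbons leaving as ethylene, so O1, C4 and the ring A pattern are fixed beforehand and no choice among ring A oxygens arises. No stereocentre is formed. The step needs chemoselectivity for alkene metathesis over Wittig-like olefination of the C4 ketone and over oligomerisation: the ketone is flanked by two ortho substituents and twisted out of plane, the only other unsaturation is aromatic because O4' carries benzyl and the prenyl group is not yet present, and six-membered ring closure at high dilution should outpace cross-metathesis. Ruthenium carbenes are passed over because the vinyl ether traps them as unreactive alkoxycarbenes, whereas the electrophilic molybdenum centre turns over oxygen-substituted alkylidenes. Loss of ethylene and the gain of the vinylogous ester conjugation of the 4-pyranone should make the closure irreversible.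

Step 6
Reactants: 9 4'-benzyloxy-5,7-dimethoxyisoflavone
Product: 10 4'-benzyloxy-5-hydroxy-7-methoxyisoflavone
Conditions: MgI2·OEt2 (3 equiv), THF, 65 °C; aqueous NH4Cl
Reagents that add atoms: none
Why: Chelation-controlled demethylation: magnesium bound between the C4 carbonyl and the C5 methoxyl activates only that methyl group towards iodide, so the C7 methoxyl and the remote 4'-benzyl ether, which cannot chelate, remain.

Step 7
Reactants: 10 4'-benzyloxy-5-hydroxy-7-methoxyisoflavone
Product: 11 4'-benzyloxy-5-hydroxy-6-iodo-7-methoxyisoflavone
Conditions: BnMe3N·ICl2 (1.1 equiv), CaCO3, CH2Cl2–MeOH, 20 °C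
Reagents that add atoms: benzyltrimethylammonium dichloroiodate, C[N+](C)(C)Cc1ccccc1.Cl[I-]Cl
Why: Electrophilic iodination of a phenol with the dichloroiodate salt under carbonate buffering; in 5-hydroxy-7-alkoxy flavonoids the free chelated hydroxyl directs this reagent to its ortho position C6, whereas C8 is the site when O5 is alkylated, and without a Lewis acid the reagent does not iodinate the benzyl-protected ring B.

Step 8
Reactants: 11 4'-benzyloxy-5-hydroxy-6-iodo-7-methoxyisoflavone
Product: 12 4',5-dihydroxy-6-iodo-7-methoxyisoflavone
Conditions: BCl3 (3 equiv), C6HMe5 (5 equiv), CH2Cl2, −78 °C; aqueous work-up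
Reagents that add atoms: none
Why: Lewis-acid debenzylation of an aryl benzyl ether with pentamethylbenzene as a non-basic scavenger for the benzyl cation; at −78 °C the C7 methyl ether and the aryl iodide are untouched, no hydrogen is used so C–I and C2=C3 survive, and the step is placed before prenylation so that no acid-sensitive alkene is present.

Step 9
Reactants: 12 4',5-dihydroxy-6-iodo-7-methoxyisoflavone; 13 tributyl(3-methylbut-2-enyl)stannane
Product: 14 gancaonin G, 5-hydroxy-3-(4-hydroxyphenyl)-7-methoxy-6-(3-methylbut-2-enyl)-4H-chromen-4-one
Conditions: Pd(PPh3)4 (10 mol%), 13 (1.5 equiv), degassed DMF, 95 °C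
Reagents that add atoms: none
Why: Stille coupling: zerovalent palladium inserts into the C6–I bond, the allylic stannane transmetalates, and reductive elimination from the less hindered primary terminus of the allyl ligand gives the 3-methylbut-2-enyl group and not the 1,1-dimethylallyl isomer; the medium is neutral and base-free, so both phenols and the pyranone are tolerated and the prenyl group meets no acid.

## Compound list

1 | 2-hydroxy-4,6-dimethoxybenzaldehyde | COc1cc(O)c(C=O)c(OC)c1 | starting material
2 | vinyl acetate | C=COC(C)=O | starting material
3 | 2,4-dimethoxy-6-(vinyloxy)benzaldehyde | C=COc1cc(OC)cc(OC)c1C=O | intermediate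
4 | 4'-(benzyloxy)acetophenone | CC(=O)c1ccc(OCc2ccccc2)cc1 | starting material
5 | 1-(benzyloxy)-4-(1-bromovinyl)benzene | C=C(Br)c1ccc(OCc2ccccc2)cc1 | intermediate
6 | 1-[4-(benzyloxy)phenyl]vinylmagnesium bromide | C=C([Mg]Br)c1ccc(OCc2ccccc2)cc1 | intermediate (not isolated)
7 | rac-2-[4-(benzyloxy)phenyl]-1-[2,4-dimethoxy-6-(vinyloxy)phenyl]prop-2-en-1-ol (racemate) | C=COc1cc(OC)cc(OC)c1C(O)C(=C)c1ccc(OCc2ccccc2)cc1 | intermediate
8 | 2-[4-(benzyloxy)phenyl]-1-[2,4-dimethoxy-6-(vinyloxy)phenyl]prop-2-en-1-one | C=COc1cc(OC)cc(OC)c1C(=O)C(=C)c1ccc(OCc2ccccc2)cc1 | intermediate
9 | 4'-benzyloxy-5,7-dimethoxyisoflavone | COc1cc(OC)c2c(c1)occ(-c1ccc(OCc3ccccc3)cc1)c2=O | intermediate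
10 | 4'-benzyloxy-5-hydroxy-7-methoxyisoflavone | COc1cc(O)c2c(c1)occ(-c1ccc(OCc3ccccc3)cc1)c2=O | intermediate
11 | 4'-benzyloxy-5-hydroxy-6-iodo-7-methoxyisoflavone | COc1cc2occ(-c3ccc(OCc4ccccc4)cc3)c(=O)c2c(O)c1I | intermediate
12 | 4',5-dihydroxy-6-iodo-7-methoxyisoflavone | COc1cc2occ(-c3ccc(O)cc3)c(=O)c2c(O)c1I | intermediate
13 | tributyl(3-methylbut-2-enyl)stannane | CCCC[Sn](CCCC)(CCCC)CC=C(C)C | starting material
14 | gancaonin G | COc1cc2occ(-c3ccc(O)cc3)c(=O)c2c(O)c1CC=C(C)C | target

## Step count and risks

Total: 9 steps. Longest linear sequence: 8 steps (1 → 3 → 7 → 8 → 9 → 10 → 11 → 12 → 14; the branch from 4 through 5 is equally long).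

**Step 5 (key step, proposed new method).** The catalyst may be consumed by Wittig-like transfer of its alkylidene to the C4 ketone, or the aryloxymethylidene may be held as a chelate by the neighbouring carbonyl oxygen so that it does not turn over. The electron-poor, 1,1-disubstituted alkene may also fail to enter the metallacycle, and enone 8 may dimerise or polymerise before it cyclises. The fallback uses known chemistry and closes ring C at O1–C2 instead. It sets out from 8: dilute aqueous HCl in THF hydrolyses the vinyl ether to 2-[4-(benzyloxy)phenyl]-1-(2-hydroxy-4,6-dimethoxyphenyl)prop-2-en-1-one F1. With K2CO3 in methanol the phenol adds to the enone methylene in an intramolecular oxa-Michael reaction, giving rac-4'-benzyloxy-5,7-dimethoxyisoflavanone F2. Dehydrogenation of F2 with DDQ in refluxing dioxane introduces the C2=C3 double bond and returns to the route at 9.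

**Step 1.** The hydrogen-bonded, doubly ortho-substituted phenol may turn the [Ir(cod)Cl]2 catalyst over poorly, and the metal may attack the aldehyde C–H bond at 100 °C. The fallback sets out from 1: alkylation with 1,2-dibromoethane and K2CO3 in DMF gives 2-(2-bromoethoxy)-4,6-dimethoxybenzaldehyde F3, and elimination of HBr with KOt-Bu in THF at 0 °C returns to the route at 3.

**Step 3.** The electron-rich bromoalkene 5 may revert to the ketone by solvolysis or lose HBr before or during the magnesium insertion, and the insertion may be incomplete. The fallback replaces the halide by a Shapiro reaction and bypasses 5 and 6. It sets out from 4, which is condensed with 2,4,6-triisopropylbenzenesulfonyl hydrazide in methanol to the (E)-hydrazone 4'-(benzyloxy)acetophenone 2,4,6-triisopropylbenzenesulfonylhydrazone F4. Two equivalents of n-BuLi in THF (−78 to 0 °C) give 1-[4-(benzyloxy)phenyl]vinyllithium F5 with loss of sulfinate and nitrogen, and addition of F5 to 3 at −78 °C returns to the route at 7.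

**Step 7.** Iodination may go partly to C8 or twice, since both free ring A positions lie between two oxygens and the preference for C6 rests only on the directing effect of the chelated hydroxyl. The fallback fixes the site by a sigmatropic shift that can reach only C6, and bypasses 11, 12 and the Stille coupling. It sets out from 10: allyl bromide and K2CO3 in DMF give 5-allyloxy-4'-benzyloxy-7-methoxyisoflavone F6. Claisen rearrangement in N,N-diethylaniline at about 190 °C moves the allyl group to the only free ortho position, giving 6-allyl-4'-benzyloxy-5-hydroxy-7-methoxyisoflavone F7. Cross-metathesis with 2-methyl-2-butene and the second-generation Grubbs catalyst RuCl2(=CHPh)(H2IMes)(PCy3) gives 4'-benzyloxy-5-hydroxy-7-methoxy-6-(3-methylbut-2-enyl)isoflavone F8. Debenzylation of F8 with BCl3 and pentamethylbenzene at −78 °C returns to the route at 14; this is the one place where the prenyl group would face the Lewis acid.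

**Step 9.** The stannane may transfer its allyl group through the tertiary terminus, giving the 1,1-dimethylallyl isomer, and transmetalation at the arylpalladium flanked by hydroxyl and methoxyl may be slow enough for reduction of the C–I bond to compete. The fallback sets out from 12: Stille coupling with allyltributylstannane and Pd(PPh3)4 in DMF, where the two allyl termini are identical, gives 6-allyl-4',5-dihydroxy-7-methoxyisoflavone F9. Cross-metathesis of F9 with 2-methyl-2-butene and the second-generation Grubbs catalyst RuCl2(=CHPh)(H2IMes)(PCy3) then returns to the route at 14.

## Further compounds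

F1 | step 5 | 2-[4-(benzyloxy)phenyl]-1-(2-hydroxy-4,6-dimethoxyphenyl)prop-2-en-1-one | C=C(C(=O)c1c(O)cc(OC)cc1OC)c1ccc(OCc2ccccc2)cc1
F2 | step 5 | rac-4'-benzyloxy-5,7-dimethoxyisoflavanone (racemate) | COc1cc(OC)c2c(c1)OCC(c1ccc(OCc3ccccc3)cc1)C2=O
F3 | step 1 | 2-(2-bromoethoxy)-4,6-dimethoxybenzaldehyde | COc1cc(OC)c(C=O)c(OCCBr)c1
F4 | step 3 | (E)-4'-(benzyloxy)acetophenone 2,4,6-triisopropylbenzenesulfonylhydrazone | C/C(=N\NS(=O)(=O)c1c(C(C)C)cc(C(C)C)cc1C(C)C)c1ccc(OCc2ccccc2)cc1
F5 | step 3 | 1-[4-(benzyloxy)phenyl]vinyllithium | [Li]C(=C)c1ccc(OCc2ccccc2)cc1
F6 | step 7 | 5-allyloxy-4'-benzyloxy-7-methoxyisoflavone | C=CCOc1cc(OC)cc2occ(-c3ccc(OCc4ccccc4)cc3)c(=O)c12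
F7 | step 7 | 6-allyl-4'-benzyloxy-5-hydroxy-7-methoxyisoflavone | C=CCc1c(OC)cc2occ(-c3ccc(OCc4ccccc4)cc3)c(=O)c2c1O
F8 | step 7 | 4'-benzyloxy-5-hydroxy-7-methoxy-6-(3-methylbut-2-enyl)isoflavone | COc1cc2occ(-c3ccc(OCc4ccccc4)cc3)c(=O)c2c(O)c1CC=C(C)C
F9 | step 9 | 6-allyl-4',5-dihydroxy-7-methoxyisoflavone | C=CCc1c(OC)cc2occ(-c3ccc(O)cc3)c(=O)c2c1O
A1 | alternative 1 | 1-[2-hydroxy-4,6-dimethoxy-5-(3-methylbut-2-enyl)phenyl]-2-[4-(methoxymethoxy)phenyl]ethanone | COCOc1ccc(CC(=O)c2c(O)cc(OC)c(CC=C(C)C)c2OC)cc1
A2 | alternative 1 | 3,5-dimethoxy-4-(3-methylbut-2-enyl)-2-(trimethylsilyl)phenyl trifluoromethanesulfonate | COc1cc(OS(=O)(=O)C(F)(F)F)c([Si](C)(C)C)c(OC)c1CC=C(C)C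
A3 | alternative 1 | [4-(methoxymethoxy)phenyl]acetic acid | COCOc1ccc(CC(=O)O)cc1
A4 | alternative 2 | 4'-O-tert-butyldimethylsilyl gancaonin G | COc1cc2occ(-c3ccc(O[Si](C)(C)C(C)(C)C)cc3)c(=O)c2c(O)c1CC=C(C)C
A5 | alternative 2 | 2-diazo-1-{5-[4-(tert-butyldimethylsilyloxy)phenyl]-4-oxo-4H-pyran-2-yl}ethanone | [N-]=[N+]=CC(=O)c1cc(=O)c(-c2ccc(O[Si](C)(C)C(C)(C)C)cc2)co1
A6 | alternative 2 | 1-methoxy-5-methylhex-4-en-1-yne | COC#CCC=C(C)C
A7 | alternative 3 | 5,7-dimethoxy-4'-(methoxymethoxy)-6-(3-methylbut-2-enyl)isoflavone | COCOc1ccc(-c2coc3cc(OC)c(CC=C(C)C)c(OC)c3c2=O)cc1
A8 | alternative 3 | 1-iodo-2,4-dimethoxy-6-{(E)-2-[4-(methoxymethoxy)phenyl]ethenyloxy}-3-(3-methylbut-2-enyl)benzene | COCOc1ccc(/C=C/Oc2cc(OC)c(CC=C(C)C)c(OC)c2I)cc1
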